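**Strategy**

Everything rests on cutting the bond between the exocyclic carbinol carbon C1′ and the chain methylene C2′. The key step is the last one: a non-8-enyl Grignard reagent adds to an oxolane-2-carbaldehyde that already carries the pentyl group and the laurate. It exploits the ring oxygen O1 on C5, the ring carbon next to C1′: magnesium bridges O1 and the aldehyde oxygen, so one operation joins both halves, sets C1′ as R (threo to C5) and gives the target without hydroxyl protecting groups. The aldehyde comes in six steps from heptanal via an α-chloroaldehyde aldol, syn reduction and a chloride displacement that closes the ring.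

Key step: step 7

Numbering used: oxolane ring O1, C2 (pentyl), C3 (laurate), C4, C5 (side chain); side chain C1′ (carbinol) to C10′.

Remark on the chemistry: the (5R) antipode of the imidazolidinone catalyst in step 1 is taken to give the (R)-chloroaldehyde, as the mirror image of the (5S)-catalyst/(S)-product pairing; this choice alone fixes the absolute configuration of the route.

**Route**

Step 1
Reactants: 1 heptanal
Product: 2 (2R)-2-chloroheptanal
Conditions: (5R)-5-benzyl-2,2,3-trimethylimidazolidin-4-one·CF3CO2H (cat.), 2,3,4,5,6,6-hexachlorocyclohexa-2,4-dien-1-one, acetone, −30 °C; used crude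
Reagents that add atoms: 2,3,4,5,6,6-hexachlorocyclohexa-2,4-dien-1-one, O=C1C(Cl)=C(Cl)C(Cl)=C(Cl)C1(Cl)Cl
Why: Enamine-mediated asymmetric α-chlorination of an aldehyde (organocatalysis): the benzyl group of the imidazolidinone shields one face of the E-enamine of 1, so chlorine is delivered to the other face and C2 is set as R under catalyst control, the configurationally labile product being used at once without chromatography.

Step 2
Reactants: 2 (2R)-2-chloroheptanal; 3 1,1-dimethoxypropan-2-one
Product: 5 (4S,5R)-5-chloro-4-hydroxy-1,1-dimethoxydecan-2-one, via lithium 3,3-dimethoxyprop-1-en-2-olate 4 (not isolated)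
Conditions: 3, LiN(iPr)2, THF, −78 °C; then 2, −78 °C; AcOH quench at −78 °C
Reagents that add atoms: none
Why: Lithium-enolate aldol addition to an α-chloroaldehyde: kinetic deprotonation of 3 at the methyl group gives 4, which adds to 2 in the Cornforth (polar Felkin–Anh) sense at −78 °C, faster than proton transfer, so that the new carbinol centre C4 (S) is set anti to the C5 chloride by the stereocentre of 2.

Step 3
Reactants: 5 (4S,5R)-5-chloro-4-hydroxy-1,1-dimethoxydecan-2-one
Product: 7 (2R,4S,5R)-5-chloro-1,1-dimethoxydecane-2,4-diol, via diethylboryl chelate 6 (not isolated)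
Conditions: Et2BOMe, THF/MeOH (4:1), −78 °C; NaBH4, −78 °C; MeOH co-evaporation (regenerates Et2BOMe)
Reagents that add atoms: none
Why: Narasaka–Prasad reduction: the diethylboryl chelate 6 fixes the β-alkoxy ketone in a half-chair and external hydride adds axially, which sets C2 (R) 1,3-syn to the C4 oxygen, while the chloride and the acetal are inert to NaBH4 at −78 °C.

Step 4
Reactants: 7 (2R,4S,5R)-5-chloro-1,1-dimethoxydecane-2,4-diol
Product: 8 (2S,3S,5R)-5-(dimethoxymethyl)-2-pentyloxolan-3-ol
Conditions: AgOTf (AgOSO2CF3), Ag2O, THF, 20 °C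
Reagents that add atoms: none
Why: Intramolecular Williamson-type etherification assisted by monovalent silver: the C2 hydroxyl displaces the secondary chloride at C5 in a 5-exo-tet closure with inversion (R chloride to S ether carbon), which gives the 2,3-cis-2,5-trans oxolane, and Ag2O scavenges the acid so that the dimethyl acetal survives.

Step 5
Reactants: 8 (2S,3S,5R)-5-(dimethoxymethyl)-2-pentyloxolan-3-ol; 9 dodecanoyl chloride
Product: 10 (2S,3S,5R)-5-(dimethoxymethyl)-2-pentyloxolan-3-yl dodecanoate
Conditions: pyridine, DMAP (cat.), CH2Cl2, 0 → 20 °C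
Reagents that add atoms: none
Why: DMAP-catalysed O-acylation with an acid chloride at the only free hydroxyl, which touches no stereocentre and leaves the base-stable acetal intact.

Step 6
Reactants: 10 (2S,3S,5R)-5-(dimethoxymethyl)-2-pentyloxolan-3-yl dodecanoate
Product: 11 (2S,3S,5R)-5-formyl-2-pentyloxolan-3-yl dodecanoate
Conditions: CF3CO2H/H2O (4:1), CH2Cl2, 0 °C; toluene azeotrope; used directly
Reagents that add atoms: water, O
Why: Acid-catalysed acetal hydrolysis through the oxocarbenium ion, under which the secondary ester and the oxolane are stable and C5, α to the new aldehyde, is not enolised.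

Step 7
Reactants: 11 (2S,3S,5R)-5-formyl-2-pentyloxolan-3-yl dodecanoate; 12 9-bromonon-1-ene
Product: 14 (2S,3S,5R)-5-[(1R)-1-hydroxydec-9-en-1-yl]-2-pentyloxolan-3-yl dodecanoate, via non-8-enylmagnesium bromide 13 (not isolated)
Conditions: 12, Mg, Et2O, 35 °C (gives 13); 11, MgBr2·OEt2 (2.5 equiv), CH2Cl2, −78 °C; add 13 (1.3 equiv), −78 °C; 0.5 M HCl, −78 → 0 °C
Reagents that add atoms: none
Why: Chelation-controlled Grignard 1,2-addition (Cram-chelate model): MgBr2 ties the aldehyde oxygen and ring oxygen O1 into a rigid five-membered chelate, and the primary alkylmagnesium 13 adds to the carbonyl carbon to form the C1′–C2′ bond. The closest known reaction type is the threo-selective addition of Grignard reagents to α-alkoxy aldehydes and oxolane-2-carbaldehydes under magnesium chelation. No ring is closed. The new stereocentre C1′ is controlled by the adjacent ring stereocentre C5: in the chelate the ring methylene C4 blocks one face, so attack comes from the face of H-5 and should give the (1′R) threo alcohol. The step needs facial selectivity and chemoselectivity for the aldehyde over the C3 laurate; the first is secured by the O1–Mg–O=C chelate, the second by the much higher electrophilicity of the magnesium-bound aldehyde at −78 °C with only a slight excess of 13. Acyl migration from O3 to the new alkoxide is disfavoured because the two oxygens lie on opposite faces of the ring, and the cold acid quench frees the target directly.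

**Compound list**

1 | heptanal | CCCCCCC=O | starting material
2 | (2R)-2-chloroheptanal | CCCCC[C@@H](Cl)C=O | intermediate
3 | 1,1-dimethoxypropan-2-one | CC(=O)C(OC)OC | starting material
4 | lithium 3,3-dimethoxyprop-1-en-2-olate | [Li]OC(=C)C(OC)OC | intermediate
5 | (4S,5R)-5-chloro-4-hydroxy-1,1-dimethoxydecan-2-one | COC(OC)C(=O)C[C@H](O)[C@H](Cl)CCCCC | intermediate
6 | (4S,5R)-5-chloro-4-(diethylboranyloxy)-1,1-dimethoxydecan-2-one (boron chelate) | COC(OC)C(=O)C[C@H](OB(CC)CC)[C@H](Cl)CCCCC | intermediate
7 | (2R,4S,5R)-5-chloro-1,1-dimethoxydecane-2,4-diol | COC(OC)[C@H](O)C[C@H](O)[C@H](Cl)CCCCC | intermediate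
8 | (2S,3S,5R)-5-(dimethoxymethyl)-2-pentyloxolan-3-ol | COC(OC)[C@H]1C[C@H](O)[C@H](CCCCC)O1 | intermediate
9 | dodecanoyl chloride | CCCCCCCCCCCC(Cl)=O | starting material
10 | (2S,3S,5R)-5-(dimethoxymethyl)-2-pentyloxolan-3-yl dodecanoate | COC(OC)[C@H]1C[C@H](OC(=O)CCCCCCCCCCC)[C@H](CCCCC)O1 | intermediate
11 | (2S,3S,5R)-5-formyl-2-pentyloxolan-3-yl dodecanoate | O=C[C@H]1C[C@H](OC(=O)CCCCCCCCCCC)[C@H](CCCCC)O1 | intermediate
12 | 9-bromonon-1-ene | C=CCCCCCCCBr | starting material
13 | non-8-enylmagnesium bromide | C=CCCCCCCC[Mg]Br | intermediate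
14 | (2S,3S,5R)-5-[(1R)-1-hydroxydec-9-en-1-yl]-2-pentyloxolan-3-yl dodecanoate | C=CCCCCCCC[C@@H](O)[C@H]1C[C@H](OC(=O)CCCCCCCCCCC)[C@H](CCCCC)O1 | target

**Step count**

Total steps: 7. Longest linear sequence: 7 steps (1 to 14).

**Steps most likely to fail**

Step 7: poor facial selectivity if chelation between O1 and the aldehyde is incomplete, so that attack from both faces competes. The fallback sets out from 11 and sets C1′ by reduction instead of addition. The Grignard reagent 13 is added at −78 °C without a chelating additive, which should give 14 together with its C1′ epimer (2S,3S,5R)-5-[(1S)-1-hydroxydec-9-en-1-yl]-2-pentyloxolan-3-yl dodecanoate F1. The mixture is oxidised with Dess–Martin periodinane to the ketone (2S,3S,5R)-5-(dec-9-enoyl)-2-pentyloxolan-3-yl dodecanoate F2. Reduction of F2 with LiBH(sec-Bu)3 in THF at −78 °C, by non-chelated Felkin–Anh delivery of hydride, should give the threo alcohol and comes back to the route at 14.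

Step 6: slow cleavage of the acetal, which is deactivated by the neighbouring ring oxygen, with loss or migration of the laurate or epimerisation at C5 if the acid is forced. The fallback sets out from 2 and unveils the aldehyde by oxidative cleavage of an alkene instead of hydrolysis. Aldol addition of the lithium enolate of (E)-4-phenylbut-3-en-2-one to 2 should give (1E,5S,6R)-6-chloro-5-hydroxy-1-phenylundec-1-en-3-one F3. Reduction with Et2BOMe/NaBH4 gives (1E,3R,5S,6R)-6-chloro-1-phenylundec-1-ene-3,5-diol F4. Closure with AgOTf/Ag2O gives (2S,3S,5R)-2-pentyl-5-[(E)-2-phenylethenyl]oxolan-3-ol F5. Acylation with 9 gives (2S,3S,5R)-2-pentyl-5-[(E)-2-phenylethenyl]oxolan-3-yl dodecanoate F6. Ozonolysis of F6 (O3, CH2Cl2, −78 °C; Me2S) comes back to the route at 11.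

Step 2: proton transfer from the acidic α-chloroaldehyde to the basic enolate, with erosion of enantiomeric purity and self-condensation, and incomplete anti selectivity. The fallback sets out from 1 and 3 and replaces the stoichiometric enolate by enamine catalysis. Heptanal is chlorinated with N-chlorosuccinimide and catalytic D-proline to racemic 2-chloroheptanal F7. In the same flask D-proline catalyses the aldol addition of 3 to F7 at the methyl side. Because F7 racemises under these conditions, dynamic kinetic resolution should funnel both enantiomers into the anti chlorohydrin, and the sequence comes back to the route at 5.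

**Further compounds**

F1 | step 7 | (2S,3S,5R)-5-[(1S)-1-hydroxydec-9-en-1-yl]-2-pentyloxolan-3-yl dodecanoate | C=CCCCCCCC[C@H](O)[C@H]1C[C@H](OC(=O)CCCCCCCCCCC)[C@H](CCCCC)O1
F2 | step 7 | (2S,3S,5R)-5-(dec-9-enoyl)-2-pentyloxolan-3-yl dodecanoate | C=CCCCCCCCC(=O)[C@H]1C[C@H](OC(=O)CCCCCCCCCCC)[C@H](CCCCC)O1
F3 | step 6 | (1E,5S,6R)-6-chloro-5-hydroxy-1-phenylundec-1-en-3-one | O=C(/C=C/c1ccccc1)C[C@H](O)[C@H](Cl)CCCCC
F4 | step 6 | (1E,3R,5S,6R)-6-chloro-1-phenylundec-1-ene-3,5-diol | c1ccccc1/C=C/[C@H](O)C[C@H](O)[C@H](Cl)CCCCC
F5 | step 6 | (2S,3S,5R)-2-pentyl-5-[(E)-2-phenylethenyl]oxolan-3-ol | c1ccccc1/C=C/[C@H]1C[C@H](O)[C@H](CCCCC)O1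
F6 | step 6 | (2S,3S,5R)-2-pentyl-5-[(E)-2-phenylethenyl]oxolan-3-yl dodecanoate | c1ccccc1/C=C/[C@H]1C[C@H](OC(=O)CCCCCCCCCCC)[C@H](CCCCC)O1
F7 | step 2 | racemic 2-chloroheptanal | CCCCCC(Cl)C=O
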